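Locants: flavanone half plain (C2–C8a) with ring B primed (1'–6'). The flavone half, and luteolin-derived compounds generally, are double-primed (ring A C5''–C8''), with its ring B triple-primed.
Cuts, in order: the six O-benzyl bonds; the biaryl bond C5'–C6'', which leaves two complete flavonoid monomers with plain C–H at both ends; C2–C1' of the flavanone (chromone + arylboronic acid); ring C of that chromone (phloroacetophenone + a C1 unit). The flavone half is luteolin itself.
Enabling feature: C5'–C6'' is the axis of a 2,2'-biphenol. C5' is the only open ortho/para position of the O4' phenol of ring B (C3' bears O, C1' bears C2). C6'' is ortho to O5'', which forms a bidentate metal pocket with the C4''=O carbonyl. Both carbons are nucleophilic, so they are joined by oxidation, with ring B reversed in polarity as a phenoxyl radical.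
Helpers: O3' stays benzylated so that ring B is a guaiacol and not a catechol, whose o-quinone would be attacked by carbon nucleophiles at C6'/C2'. O4'–H and O5''–H are the only free hydroxyls at the coupling, and all masks leave in one final hydrogenolysis.
Forward order: ring C of the flavanone half is closed as a chromone, ring B is added at C2, O4' is unmasked, the tri-O-benzylated luteolin is joined, and the product is deprotected.
Stereochemistry: C2 (S) is set by ligand control in a rhodium-catalysed asymmetric 1,4-addition and is afterwards exposed only to base-free media.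

Key step: step 9

Assumption 1: the C5'–C6'' axis (ortho substituents O4', O5'', O7'') is taken to rotate freely at room temperature, since the target carries no axial descriptor. Rotamers of benzylated intermediates should converge on deprotection.
Assumption 2: the sense of induction in step 6 is taken from the accepted model for rhodium/(S)-biaryl bisphosphine additions to cyclic enones, which translates to 2S here. If it proved opposite, the (R)-ligand would be used.

Step 1
Reactants: 1 2',4',6'-trihydroxyacetophenone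
Product: 2 1-[2,4-bis(benzyloxy)-6-hydroxyphenyl]ethan-1-one
Conditions: BnBr (2.1 equiv), K2CO3 (2.2 equiv), DMF, 60 °C
Reagents that add atoms: benzyl bromide, BrCc1ccccc1
Why: Williamson etherification, in which the hydroxyls not tied up in the hydrogen bond to the acetyl carbonyl are alkylated first, so the reaction should stop at the chelated monophenol.

Step 2
Reactants: 2 1-[2,4-bis(benzyloxy)-6-hydroxyphenyl]ethan-1-one
Product: 4 5,7-bis(benzyloxy)-4H-chromen-4-one, via enaminone 3 (not isolated)
Conditions: Me2NCH(OMe)2, toluene, 100 °C; then 2 M HCl, CH2Cl2, 40 °C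
Reagents that add atoms: N,N-dimethylformamide dimethyl acetal, COC(OC)N(C)C
Why: Enaminone route to chromones, in which the methyl ketone condenses with the amide acetal and acid then triggers intramolecular oxa-Michael addition of the free phenol and loss of dimethylamine, closing ring C.

Step 3
Reactants: 5 2-(benzyloxy)phenol
Product: 6 2-(benzyloxy)-4-bromophenol
Conditions: NBS (1.0 equiv), MeCN, 0 °C
Reagents that add atoms: N-bromosuccinimide, O=C1CCC(=O)N1Br
Why: Electrophilic aromatic bromination directed para to the free hydroxyl, the stronger donor, as in the conversion of guaiacol into 4-bromoguaiacol.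

Step 4
Reactants: 6 2-(benzyloxy)-4-bromophenol
Product: 7 [2-(benzyloxy)-4-bromophenoxy](tert-butyl)dimethylsilane
Conditions: TBSCl, imidazole, CH2Cl2, rt
Reagents that add atoms: tert-butyldimethylsilyl chloride, CC(C)(C)[Si](C)(C)Cl
Why: Standard silylation of a phenol, giving a silyl ether orthogonal to the benzyl ethers that marks the future O4' as the one oxygen to be freed before the coupling.

Step 5
Reactants: 7 [2-(benzyloxy)-4-bromophenoxy](tert-butyl)dimethylsilane
Product: 10 {3-(benzyloxy)-4-[(tert-butyldimethylsilyl)oxy]phenyl}boronic acid, via aryllithium 8 (not isolated), via lithium triisopropoxyborate 9 (not isolated)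
Conditions: n-BuLi, THF, −78 °C; B(OiPr)3, −78 °C to rt; 1 M HCl work-up
Reagents that add atoms: triisopropyl borate, CC(C)OB(OC(C)C)OC(C)C; water, O
Why: Bromine–lithium exchange should outrun attack on the benzyl or silyl ether at −78 °C, and borate trapping followed by mild hydrolysis is the standard route to arylboronic acids.

Step 6
Reactants: 4 5,7-bis(benzyloxy)-4H-chromen-4-one; 10 {3-(benzyloxy)-4-[(tert-butyldimethylsilyl)oxy]phenyl}boronic acid
Product: 11 (2S)-5,7-bis(benzyloxy)-2-{3-(benzyloxy)-4-[(tert-butyldimethylsilyl)oxy]phenyl}-2,3-dihydro-4H-chromen-4-one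
Conditions: 10 (1.5 equiv), [Rh(OH)(cod)]2 (1.5 mol %), (S)-MeO-F12-BIPHEP [(S)-6,6'-dimethoxy-2,2'-bis[bis(3,4,5-trifluorophenyl)phosphino]biphenyl, 3.3 mol %], CH2Cl2/H2O (10:1), 20 °C
Reagents that add atoms: none
Why: Hayashi–Miyaura asymmetric 1,4-addition of an arylboronic acid to a 5,7-dioxygenated chromone, in which the aryl–rhodium species on the electron-poor (S)-bisphosphine should insert C2=C3 from one face and set C2 as S, while low temperature and fast protonation of the oxa-π-allyl rhodium intermediate guard against ring opening.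

Step 7
Reactants: 11 (2S)-5,7-bis(benzyloxy)-2-{3-(benzyloxy)-4-[(tert-butyldimethylsilyl)oxy]phenyl}-2,3-dihydro-4H-chromen-4-one
Product: 12 (2S)-5,7-bis(benzyloxy)-2-[3-(benzyloxy)-4-hydroxyphenyl]-2,3-dihydro-4H-chromen-4-one (5,7,3'-tri-O-benzyl-(S)-eriodictyol)
Conditions: HF·pyridine, THF, 0 °C to rt
Reagents that add atoms: none
Why: Fluoride-induced cleavage of the aryl silyl ether in an acidic medium, so that no 4'-phenolate forms that could open ring C through a quinone methide and racemise C2.

Step 8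
Reactants: 13 luteolin
Product: 14 7-(benzyloxy)-2-[3,4-bis(benzyloxy)phenyl]-5-hydroxy-4H-chromen-4-one (7,3',4'-tri-O-benzylluteolin)
Conditions: BnBr (3.2 equiv), K2CO3 (3.5 equiv), DMF, rt
Reagents that add atoms: benzyl bromide, BrCc1ccccc1
Why: Williamson etherification, in which the 5-hydroxyl is hydrogen-bonded to the C4 carbonyl and least reactive, so three equivalents of halide should leave exactly this hydroxyl free.

Step 9
Reactants: 12 (2S)-5,7-bis(benzyloxy)-2-[3-(benzyloxy)-4-hydroxyphenyl]-2,3-dihydro-4H-chromen-4-one; 14 7-(benzyloxy)-2-[3,4-bis(benzyloxy)phenyl]-5-hydroxy-4H-chromen-4-one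
Product: 15 6-{3-(benzyloxy)-5-[(2S)-5,7-bis(benzyloxy)-4-oxo-3,4-dihydro-2H-chromen-2-yl]-2-hydroxyphenyl}-7-(benzyloxy)-2-[3,4-bis(benzyloxy)phenyl]-5-hydroxy-4H-chromen-4-one (hexa-O-benzyl biflavonoid)
Conditions: 14 (3 equiv), FeCl3 (20 mol %), t-BuOOt-Bu (1.5 equiv), (CF3)2CHOH/CH2Cl2 (2:1), rt, N2; 12 added over 6 h by syringe pump; excess 14 recovered
Reagents that add atoms: none
Why: Both phenols should exchange onto trivalent iron, 14 through the bidentate O5''/C4''=O pocket and 12 through O4'; the peroxide then oxidises the electron-rich guaiacol ligand to a bound phenoxyl radical with spin on O4', C1', C3' and C5', C6'' of the bound 5''-phenolate attacks C5', and loss of one more electron and two protons rearomatises both rings to the 2,2'-biphenol. The closest known reaction type is the iron-catalysed oxidative phenol–phenol cross-coupling in fluorinated alcohols (chelated radical–anion coupling), supported by the anodic cross-coupling of 4-alkylguaiacols with oxygenated arenes, both of which bond the free ortho carbon of the guaiacol. No ring is closed and no stereocentre is made, C2 is a spectator in the base-free medium, and the new axis is taken as freely rotating. Within 12 the site is secured because C3' (OBn) and C1' (bearing C2) are blocked, so C5' is the only open spin-bearing carbon, and because the O3' benzyl group forbids the o-quinone that would steer a carbon nucleophile to C6' or C2'. Within 14 the site is secured because only C6'' is ortho to the iron-bound O5'' while C8'' is para and out of reach of an inner-sphere coupling, in line with the C6 preference of electrophiles for 5-hydroxy-7-alkoxyflavones. Chemoselectivity is secured because O4'–H is the only unchelated free phenol and therefore the only easily oxidised site, because ring A of 12 has no free hydroxyl and cannot become a bound phenolate, and because excess 14 and slow addition of 12 hold down homocoupling.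

Step 10
Reactants: 15 hexa-O-benzyl biflavonoid
Product: 16 6-{5-[(2S)-5,7-dihydroxy-4-oxo-3,4-dihydro-2H-chromen-2-yl]-2,3-dihydroxyphenyl}-2-(3,4-dihydroxyphenyl)-5,7-dihydroxy-4H-chromen-4-one (target)
Conditions: H2 (1 atm), Pd/C (10 wt %), THF/MeOH (1:1), AcOH (1 vol %), rt
Reagents that add atoms: none
Why: Catalytic hydrogenolysis of the six aryl benzyl ethers under weakly acidic conditions, which should leave the flavone C2''=C3'' bond, both carbonyl groups and the base-sensitive stereocentre C2 untouched.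

Compound list
1 | 2',4',6'-trihydroxyacetophenone | CC(=O)c1c(O)cc(O)cc1O | starting material
2 | 1-[2,4-bis(benzyloxy)-6-hydroxyphenyl]ethan-1-one | CC(=O)c1c(O)cc(OCc2ccccc2)cc1OCc1ccccc1 | intermediate
3 | (E)-1-[2,4-bis(benzyloxy)-6-hydroxyphenyl]-3-(dimethylamino)prop-2-en-1-one (enaminone, not isolated) | CN(C)/C=C/C(=O)c1c(O)cc(OCc2ccccc2)cc1OCc1ccccc1 | intermediate
4 | 5,7-bis(benzyloxy)-4H-chromen-4-one | O=c1ccoc2cc(OCc3ccccc3)cc(OCc3ccccc3)c12 | intermediate
5 | 2-(benzyloxy)phenol | Oc1ccccc1OCc1ccccc1 | starting material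
6 | 2-(benzyloxy)-4-bromophenol | Oc1ccc(Br)cc1OCc1ccccc1 | intermediate
7 | [2-(benzyloxy)-4-bromophenoxy](tert-butyl)dimethylsilane | CC(C)(C)[Si](C)(C)Oc1ccc(Br)cc1OCc1ccccc1 | intermediate
8 | {3-(benzyloxy)-4-[(tert-butyldimethylsilyl)oxy]phenyl}lithium (not isolated) | [Li]c1ccc(O[Si](C)(C)C(C)(C)C)c(OCc2ccccc2)c1 | intermediate
9 | lithium {3-(benzyloxy)-4-[(tert-butyldimethylsilyl)oxy]phenyl}triisopropoxyborate (not isolated) | [Li+].CC(C)O[B-](OC(C)C)(OC(C)C)c1ccc(O[Si](C)(C)C(C)(C)C)c(OCc2ccccc2)c1 | intermediate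
10 | {3-(benzyloxy)-4-[(tert-butyldimethylsilyl)oxy]phenyl}boronic acid | OB(O)c1ccc(O[Si](C)(C)C(C)(C)C)c(OCc2ccccc2)c1 | intermediate
11 | (2S)-5,7-bis(benzyloxy)-2-{3-(benzyloxy)-4-[(tert-butyldimethylsilyl)oxy]phenyl}-2,3-dihydro-4H-chromen-4-one | O=C1C[C@@H](c2ccc(O[Si](C)(C)C(C)(C)C)c(OCc3ccccc3)c2)Oc2cc(OCc3ccccc3)cc(OCc3ccccc3)c21 | intermediate
12 | (2S)-5,7-bis(benzyloxy)-2-[3-(benzyloxy)-4-hydroxyphenyl]-2,3-dihydro-4H-chromen-4-one | O=C1C[C@@H](c2ccc(O)c(OCc3ccccc3)c2)Oc2cc(OCc3ccccc3)cc(OCc3ccccc3)c21 | intermediate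
13 | luteolin, 2-(3,4-dihydroxyphenyl)-5,7-dihydroxy-4H-chromen-4-one | O=c1cc(-c2ccc(O)c(O)c2)oc2cc(O)cc(O)c12 | starting material
14 | 7-(benzyloxy)-2-[3,4-bis(benzyloxy)phenyl]-5-hydroxy-4H-chromen-4-one | O=c1cc(-c2ccc(OCc3ccccc3)c(OCc3ccccc3)c2)oc2cc(OCc3ccccc3)cc(O)c12 | intermediate
15 | 6-{3-(benzyloxy)-5-[(2S)-5,7-bis(benzyloxy)-4-oxo-3,4-dihydro-2H-chromen-2-yl]-2-hydroxyphenyl}-7-(benzyloxy)-2-[3,4-bis(benzyloxy)phenyl]-5-hydroxy-4H-chromen-4-one | O=C1C[C@@H](c2cc(OCc3ccccc3)c(O)c(-c3c(OCc4ccccc4)cc4oc(-c5ccc(OCc6ccccc6)c(OCc6ccccc6)c5)cc(=O)c4c3O)c2)Oc2cc(OCc3ccccc3)cc(OCc3ccccc3)c21 | intermediate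
16 | 6-{5-[(2S)-5,7-dihydroxy-4-oxo-3,4-dihydro-2H-chromen-2-yl]-2,3-dihydroxyphenyl}-2-(3,4-dihydroxyphenyl)-5,7-dihydroxy-4H-chromen-4-one | O=C1C[C@@H](c2cc(O)c(O)c(-c3c(O)cc4oc(-c5ccc(O)c(O)c5)cc(=O)c4c3O)c2)Oc2cc(O)cc(O)c21 | target

Total step count: 10
Longest linear sequence: 7 steps (steps 3, 4, 5, 6, 7, 9, 10)

Steps most likely to fail

1. Step 9.
- What may go wrong: homocoupling of the guaiacol at C5'; attack through C8'' or through ring A of a second flavanone molecule; saturation of the iron centre by the chelating flavone; hydrogen abstraction at C2 or at benzylic CH2 groups, with dehydrogenation or erosion of configuration; acid-induced loss of benzyl groups.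
- Fallback (sets out from 6, 14 and 4, comes back at 16): the biaryl bond is made by Suzuki–Miyaura coupling before the stereocentre exists, so that no base ever meets the flavanone.
- Compound 6 is iodinated at its free ortho position (NIS, MeCN, 0 °C) to 2-(benzyloxy)-4-bromo-6-iodophenol F1 and benzylated (BnBr, K2CO3, DMF) to 1,2-bis(benzyloxy)-5-bromo-3-iodobenzene F2.
- Selective iodine–magnesium exchange (iPrMgCl·LiCl, THF, −40 °C) and a quench with 2-isopropoxy-4,4,5,5-tetramethyl-1,3,2-dioxaborolane give 2-[2,3-bis(benzyloxy)-5-bromophenyl]-4,4,5,5-tetramethyl-1,3,2-dioxaborolane F3.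
- Compound 14 is iodinated ortho to its free hydroxyl (BnMe3N ICl2, CaCO3, CH2Cl2/MeOH) to 7-(benzyloxy)-2-[3,4-bis(benzyloxy)phenyl]-5-hydroxy-6-iodo-4H-chromen-4-one F4.
- Coupling of F3 and F4 (Pd(PPh3)4, K2CO3, dioxane/H2O, 80 °C), in which the aryl iodide should react ahead of the aryl bromide, gives 7-(benzyloxy)-6-[2,3-bis(benzyloxy)-5-bromophenyl]-2-[3,4-bis(benzyloxy)phenyl]-5-hydroxy-4H-chromen-4-one F5.
- Miyaura borylation (B2pin2, PdCl2(dppf), KOAc, dioxane) gives the corresponding 5-(4,4,5,5-tetramethyl-1,3,2-dioxaborolan-2-yl)phenyl flavone F6.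
- This boronate is added to chromone 4 with the catalyst of step 6 at slightly higher temperature to give the 4'-O-benzyl ether of 15 (hepta-O-benzyl biflavonoid) F7, and hydrogenolysis as in step 10 gives 16.

2. Step 6.
- What may go wrong: β-elimination of the aryloxide from the rhodium enolate (ring opening); further 1,2-addition to the product ketone; protodeboronation; slow insertion into the 5-benzyloxy-substituted chromone.
- Fallback (sets out from 7 and 2, comes back at 12): asymmetric catalysis is replaced by a racemic chalcone route with resolution and recycling.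
- Compound 7 is lithiated as in step 5 and quenched with DMF to give 3-(benzyloxy)-4-[(tert-butyldimethylsilyl)oxy]benzaldehyde F8.
- Claisen–Schmidt condensation with 2 (concentrated KOH, EtOH, rt), in which the silyl ether is lost, gives (E)-1-[2,4-bis(benzyloxy)-6-hydroxyphenyl]-3-[3-(benzyloxy)-4-hydroxyphenyl]prop-2-en-1-one F9.
- NaOAc in refluxing EtOH closes ring C by oxa-Michael addition to racemic 5,7-bis(benzyloxy)-2-[3-(benzyloxy)-4-hydroxyphenyl]-2,3-dihydro-4H-chromen-4-one F10.
- Preparative chromatography on a cellulose tris(3,5-dimethylphenylcarbamate) phase delivers 12. The (2R)-5,7-bis(benzyloxy)-2-[3-(benzyloxy)-4-hydroxyphenyl]-2,3-dihydro-4H-chromen-4-one F11 is re-equilibrated with NaOAc and recycled.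

3. Step 10.
- What may go wrong: over-reduction (saturation of C2''=C3'', hydrogenolysis of the benzylic C2–O1 bond); debenzylation stalling when partly deprotected material precipitates on the catalyst.
- Fallback (sets out from 15, comes back at 16): non-reductive Lewis-acid debenzylation with BCl3 and pentamethylbenzene as cation scavenger in CH2Cl2 at −78 °C, followed by a methanol quench. No new compound is made (entry F0).

Further compounds
F1 | step 9 | 2-(benzyloxy)-4-bromo-6-iodophenol | Oc1c(I)cc(Br)cc1OCc1ccccc1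
F2 | step 9 | 1,2-bis(benzyloxy)-5-bromo-3-iodobenzene | Brc1cc(I)c(OCc2ccccc2)c(OCc2ccccc2)c1
F3 | step 9 | 2-[2,3-bis(benzyloxy)-5-bromophenyl]-4,4,5,5-tetramethyl-1,3,2-dioxaborolane | Brc1cc(B2OC(C)(C)C(C)(C)O2)c(OCc2ccccc2)c(OCc2ccccc2)c1
F4 | step 9 | 7-(benzyloxy)-2-[3,4-bis(benzyloxy)phenyl]-5-hydroxy-6-iodo-4H-chromen-4-one | O=c1cc(-c2ccc(OCc3ccccc3)c(OCc3ccccc3)c2)oc2cc(OCc3ccccc3)c(I)c(O)c12
F5 | step 9 | 7-(benzyloxy)-6-[2,3-bis(benzyloxy)-5-bromophenyl]-2-[3,4-bis(benzyloxy)phenyl]-5-hydroxy-4H-chromen-4-one | O=c1cc(-c2ccc(OCc3ccccc3)c(OCc3ccccc3)c2)oc2cc(OCc3ccccc3)c(-c3cc(Br)cc(OCc4ccccc4)c3OCc3ccccc3)c(O)c12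
F6 | step 9 | 7-(benzyloxy)-6-[2,3-bis(benzyloxy)-5-(4,4,5,5-tetramethyl-1,3,2-dioxaborolan-2-yl)phenyl]-2-[3,4-bis(benzyloxy)phenyl]-5-hydroxy-4H-chromen-4-one | O=c1cc(-c2ccc(OCc3ccccc3)c(OCc3ccccc3)c2)oc2cc(OCc3ccccc3)c(-c3cc(B4OC(C)(C)C(C)(C)O4)cc(OCc4ccccc4)c3OCc3ccccc3)c(O)c12
F7 | step 9 | 4'-O-benzyl ether of 15 (hepta-O-benzyl biflavonoid, 2S) | O=C1C[C@@H](c2cc(OCc3ccccc3)c(OCc3ccccc3)c(-c3c(OCc4ccccc4)cc4oc(-c5ccc(OCc6ccccc6)c(OCc6ccccc6)c5)cc(=O)c4c3O)c2)Oc2cc(OCc3ccccc3)cc(OCc3ccccc3)c21
F8 | step 6 | 3-(benzyloxy)-4-[(tert-butyldimethylsilyl)oxy]benzaldehyde | O=Cc1ccc(O[Si](C)(C)C(C)(C)C)c(OCc2ccccc2)c1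
F9 | step 6 | (E)-1-[2,4-bis(benzyloxy)-6-hydroxyphenyl]-3-[3-(benzyloxy)-4-hydroxyphenyl]prop-2-en-1-one | O=C(/C=C/c1ccc(O)c(OCc2ccccc2)c1)c1c(O)cc(OCc2ccccc2)cc1OCc1ccccc1
F10 | step 6 | racemic 5,7-bis(benzyloxy)-2-[3-(benzyloxy)-4-hydroxyphenyl]-2,3-dihydro-4H-chromen-4-one | O=C1CC(c2ccc(O)c(OCc3ccccc3)c2)Oc2cc(OCc3ccccc3)cc(OCc3ccccc3)c21
F11 | step 6 | (2R)-5,7-bis(benzyloxy)-2-[3-(benzyloxy)-4-hydroxyphenyl]-2,3-dihydro-4H-chromen-4-one | O=C1C[C@H](c2ccc(O)c(OCc3ccccc3)c2)Oc2cc(OCc3ccccc3)cc(OCc3ccccc3)c21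
F0 | step 10 | none | none
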